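**Plan**

- Feature: on the benzene ring, C1 carries the quaternary carbinol carbon and the neighbouring C2 carries the phenolic oxygen. That oxygen, C2, C1, the carbinol carbon and the carbon of its free CH2OH arm are the five ring atoms of a 3-hydroxybenzofuran-2(3H)-one once the CH2OH carbon is raised to the carboxyl level.
- Cuts: the CH2OH/phenol pair is traced back to the lactone C(=O)–O. The aryl C1–C(quaternary) bond and the lactone O–C(=O) bond are then cut together, giving a phenol and an α-keto ester. Each ester is finally cut at its alkyl C–O bond (benzylic CH2–O and pyruvate CH2–O).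
- Forward: each acid is attached as a nucleophile (one step per fragment). The fragments are joined at the quaternary carbon while the only new ring, the five-membered lactone fused to the benzene ring, closes in the same flask. NaBH4 then opens that ring to the phenol and the primary alcohol.
- Stereochemistry: the (R) centre of the 2-methylbutanoate and the Z double bond of the angelate (angeloyl = (2Z)-2-methylbut-2-enoyl) are bought and never activated. The quaternary centre is set in the joining step by (R)-BINOL on tetravalent titanium as (3S) in the lactone, which becomes (R) in the target through a change of priorities only.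

Key step: step 3

Assumption: (R)-2-methylbutanoic acid and angelic acid are bought as single isomers, and the face selected by (R)-BINOL is assigned by analogy; should the opposite C3 epimer form, (S)-BINOL is used in exactly the same way.

**Route**

Step 1
Reactants: 1 3-hydroxybenzyl alcohol; 2 (2R)-2-methylbutanoic acid
Product: 3 3-hydroxybenzyl (2R)-2-methylbutanoate
Conditions: PPh3, DIAD, THF, 0 °C to rt
Reagents that add atoms: none
Why: Mitsunobu esterification, in which the benzylic alcohol is activated as its alkoxyphosphonium ion and displaced by the carboxylate, which is far more acidic than the phenol and therefore the competent nucleophile, so the phenol stays free and the acid, never turned into an acyl donor, cannot lose its α-configuration through a ketene or enolate.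

Step 2
Reactants: 4 angelic acid; 5 ethyl bromopyruvate
Product: 7 ethyl 3-(angeloyloxy)-2-oxopropanoate, via cesium angelate 6 (not isolated)
Conditions: Cs2CO3 (0.5 equiv), DMF, 0 °C; then 5, 0 °C to rt; azeotropic drying with PhMe
Reagents that add atoms: none
Why: SN2 O-alkylation of a carboxylate by an α-bromo ketone, a standard route to α-acyloxy ketones, in which the angelic acid acts only as a nucleophile so the Z double bond is not exposed to the acyl activation that turns angelates into tiglates.

Step 3
Reactants: 3 3-hydroxybenzyl (2R)-2-methylbutanoate; 7 ethyl 3-(angeloyloxy)-2-oxopropanoate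
Product: 9 [(3S)-3-hydroxy-6-({[(2R)-2-methylbutanoyl]oxy}methyl)-2-oxo-2,3-dihydro-1-benzofuran-3-yl]methyl (2Z)-2-methylbut-2-enoate, via hydroxy ester 8 (not isolated)
Conditions: (R)-BINOL/Ti(OiPr)4 (1:1, 20 mol %), 4 Å MS, PhMe, iPrOH stripped; 3, then 7 added slowly, 0 °C to rt; then CSA (cat.), rt
Reagents that add atoms: none
Why: Proposed new method: phenol 3 exchanges onto (R)-(BINOLate)Ti(OiPr)2 to give the aryloxide (R)-(BINOLate)Ti(OiPr)(OAr) (Ar = aryl group of 3), which binds the 1,2-dicarbonyl unit of 7 at the same tetravalent titanium centre, so that the ring carbon ortho to the aryloxide oxygen adds to the keto carbon through a six-membered cyclic transition state (inner-sphere Friedel–Crafts hydroxyalkylation) and rearomatisation leaves hydroxy ester 8. The closest known reaction types are the ortho-specific hydroxyalkylation of titanium and magnesium phenolates with pyruvates and glyoxylates and the enantioselective Friedel–Crafts alkylation–lactonisation of naphthols and electron-rich phenols with trifluoropyruvate; what is new is the pairing of an enolisable 3-acyloxypyruvate with a phenol of ordinary nucleophilicity under binaphtholate control. The one new ring, the five-membered lactone, closes by 5-exo-trig acyl substitution of the phenolic oxygen at the ethyl ester, which expels ethanol and returns the titanium as an ethoxide ready for the next phenol. The C3 stereocentre is set in the C–C bond-forming event by the binaphtholate, which shields one face of the chelated ketone; with the CH2O-angelate arm in the place of the aldehyde hydrogen, the facial sense known for glyoxylate additions under (R)-BINOL and tetravalent titanium corresponds to the (3S) lactone. The step needs ortho rather than para attack and the less hindered of the two ortho carbons, which the intramolecular delivery and the crowding of the carbon flanked by OH and CH2O should secure, and it needs addition to outrun enolisation and Meerwein–Ponndorf–Verley hydride transfer from isopropoxide, which slow addition of 7, low temperature and removal of iPrOH should secure.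

Step 4
Reactants: 9 [(3S)-3-hydroxy-6-({[(2R)-2-methylbutanoyl]oxy}methyl)-2-oxo-2,3-dihydro-1-benzofuran-3-yl]methyl (2Z)-2-methylbut-2-enoate
Product: 11 (2R)-2,3-dihydroxy-2-[2-hydroxy-4-({[(2R)-2-methylbutanoyl]oxy}methyl)phenyl]propyl (2Z)-2-methylbut-2-enoate, via hydroxy aldehyde 10 (not isolated)
Conditions: NaBH4, THF–EtOH, −20 to 0 °C; AcOH quench at −20 °C
Reagents that add atoms: none
Why: NaBH4 reduction of an activated ester, in which the lactone, being both an aryl ester and an α-hydroxy ester, takes up hydride far faster than the two alkyl esters, opens to the phenoxide and hydroxy aldehyde 10 and is reduced at once to the primary alcohol, while the low temperature and cold acidic quench should keep the angelate from migrating between the two primary oxygens (a shift that would erase the quaternary centre), so the centre itself is untouched and only its descriptor changes from (3S) to (2R).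

**Compound list**

1 | 3-hydroxybenzyl alcohol | OCc1cccc(O)c1 | starting material
2 | (2R)-2-methylbutanoic acid | CC[C@@H](C)C(=O)O | starting material
3 | 3-hydroxybenzyl (2R)-2-methylbutanoate | CC[C@@H](C)C(=O)OCc1cccc(O)c1 | intermediate
4 | angelic acid, (2Z)-2-methylbut-2-enoic acid | C/C=C(/C)C(=O)O | starting material
5 | ethyl bromopyruvate, ethyl 3-bromo-2-oxopropanoate | CCOC(=O)C(=O)CBr | starting material
6 | cesium (2Z)-2-methylbut-2-enoate (cesium angelate; formed in the flask in step 2, not isolated) | C/C=C(/C)C(=O)[O-].[Cs+] | intermediate
7 | ethyl 3-{[(2Z)-2-methylbut-2-enoyl]oxy}-2-oxopropanoate | C/C=C(/C)C(=O)OCC(=O)C(=O)OCC | intermediate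
8 | ethyl (2S)-2-hydroxy-2-[2-hydroxy-4-({[(2R)-2-methylbutanoyl]oxy}methyl)phenyl]-3-{[(2Z)-2-methylbut-2-enoyl]oxy}propanoate (formed in the flask in step 3, not isolated) | C/C=C(/C)C(=O)OC[C@](O)(C(=O)OCC)c1ccc(COC(=O)[C@H](C)CC)cc1O | intermediate
9 | [(3S)-3-hydroxy-6-({[(2R)-2-methylbutanoyl]oxy}methyl)-2-oxo-2,3-dihydro-1-benzofuran-3-yl]methyl (2Z)-2-methylbut-2-enoate | C/C=C(/C)C(=O)OC[C@](O)(C(=O)O2)c1ccc(COC(=O)[C@H](C)CC)cc12 | intermediate
10 | (2S)-2-hydroxy-2-[2-hydroxy-4-({[(2R)-2-methylbutanoyl]oxy}methyl)phenyl]-3-oxopropyl (2Z)-2-methylbut-2-enoate (formed in the flask in step 4, not isolated) | C/C=C(/C)C(=O)OC[C@](O)(C=O)c1ccc(COC(=O)[C@H](C)CC)cc1O | intermediate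
11 | (2R)-2,3-dihydroxy-2-[2-hydroxy-4-({[(2R)-2-methylbutanoyl]oxy}methyl)phenyl]propyl (2Z)-2-methylbut-2-enoate | C/C=C(/C)C(=O)OC[C@](O)(CO)c1ccc(COC(=O)[C@H](C)CC)cc1O | target

**Count**

Total steps: 4. Longest linear sequence: 3 steps (step 1 or step 2, then steps 3 and 4).

**Steps most likely to fail**

Step 3 (proposed new method). The titanium aryloxide may add too slowly to the enolisable keto ester, the catalyst may fail to turn over, isopropoxide may reduce the keto group, or the facial selectivity may be poor. The fallback uses known chemistry, moves the stereocontrol into a chiral ester group and makes the titanium stoichiometric; it sets out from phenol 3 and cesium angelate 6 and returns at lactone 9. Bromopyruvic acid is esterified with menthol (whichever enantiomer gives the S carbinol centre in F3; TsOH cat., PhMe, water removal) to menthyl 3-bromo-2-oxopropanoate F1. F1 alkylates 6 under the conditions of step 2 to give menthyl 3-(angeloyloxy)-2-oxopropanoate F2. Phenol 3 is converted with one equivalent of TiCl4 (CH2Cl2, −78 °C) into ArOTiCl3 and treated with F2. This ortho-specific hydroxyalkylation of aryloxytitanium trichlorides with pyruvates, with diastereoselection by a menthyl ester, is established and should give the menthyl hydroxy ester F3. Its minor diastereomer should be removable by chromatography because the auxiliary sits next to the new centre. TsOH (cat.) in PhMe at 60 °C should then close the lactone with loss of menthol and deliver 9.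

Step 4. Hydride may also attack the alkyl esters, or the basic medium may drive acyl migration that scrambles the angelate and erodes the quaternary centre. The fallback stages the reduction so that no alkoxide meets the angelate under basic conditions; it sets out from 9 and returns at 11. LiAlH(OtBu)3 (THF, −78 to −40 °C), known to take aryl esters only to the aldehyde level and to leave alkyl esters alone, should give the cyclic lactol [(3S)-2,3-dihydroxy-6-({[(2R)-2-methylbutanoyl]oxy}methyl)-2,3-dihydro-1-benzofuran-3-yl]methyl (2Z)-2-methylbut-2-enoate F4, the ring tautomer of 10. NaBH(OAc)3 in AcOH–MeCN at 0 °C should then reduce the open aldehyde form under acidic, hydroxyl-directed conditions to 11.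

Step 2. Base may induce self-condensation of ethyl bromopyruvate, or the angelate may isomerise from Z to E during alkylation and work-up. The fallback unveils the ketone last and under neutral conditions; it sets out from 4 and returns at 7. Angelic acid opens commercial ethyl oxirane-2-carboxylate at the terminal carbon (Cs2CO3 10 mol %, DMF, 50 °C) to give racemic ethyl 2-hydroxy-3-(angeloyloxy)propanoate F5. Dess–Martin periodinane (CH2Cl2, NaHCO3, rt) should oxidise F5 to 7.

**Further compounds**

F1 | step 3 | menthyl 3-bromo-2-oxopropanoate (one enantiomer; configuration of the menthyl group not encoded in the SMILES of F1–F3) | BrCC(=O)C(=O)OC1CC(C)CCC1C(C)C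
F2 | step 3 | menthyl 3-{[(2Z)-2-methylbut-2-enoyl]oxy}-2-oxopropanoate | C/C=C(/C)C(=O)OCC(=O)C(=O)OC1CC(C)CCC1C(C)C
F3 | step 3 | menthyl (2S)-2-hydroxy-2-[2-hydroxy-4-({[(2R)-2-methylbutanoyl]oxy}methyl)phenyl]-3-{[(2Z)-2-methylbut-2-enoyl]oxy}propanoate | C/C=C(/C)C(=O)OC[C@](O)(C(=O)OC1CC(C)CCC1C(C)C)c1ccc(COC(=O)[C@H](C)CC)cc1O
F4 | step 4 | [(3S)-2,3-dihydroxy-6-({[(2R)-2-methylbutanoyl]oxy}methyl)-2,3-dihydro-1-benzofuran-3-yl]methyl (2Z)-2-methylbut-2-enoate, both C2 epimers | C/C=C(/C)C(=O)OC[C@](O)(C(O)O2)c1ccc(COC(=O)[C@H](C)CC)cc12
F5 | step 2 | ethyl 2-hydroxy-3-{[(2Z)-2-methylbut-2-enoyl]oxy}propanoate, racemic | C/C=C(/C)C(=O)OCC(O)C(=O)OCC
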